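## Analysis of the target

- The target is the vanillate (4-hydroxy-3-methoxybenzoate) ester of a monocyclic, humulane-type C15 diol. The ring is an 11-membered carbocycle: C1 (ester carbinol), C2=C3 (E, methyl on C3), C4 (free carbinol), C5 (CH2), C6=C7 (Z, methyl on C7), C8–C10 (CH2) and C11 (quaternary, gem-dimethyl), which closes back to C1.
- There are two stereocentres, C1 (R) and C4 (S). They are 1,4-related across the E alkene, both allylic, and no ring fusion relates them. The two alkene geometries are further stereo-elements.
- Sensitive groups: the allylic benzoate (ionisation, SN2′), the free phenol, and the unit C2=C3–C4(OH)–C5–C6=C7, a 3-hydroxy-1,5-diene that can undergo oxy-Cope ring contraction as its alkoxide.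
- The difficulties are the medium ring (entropy, transannular strain), a Z trisubstituted alkene inside it, and a neopentylic carbinol C1 that must carry the ester while the less hindered C4–OH stays free.
- The feature that invites the chosen move: C1 and C7 are 1,6-related across the ring, and C1 is flanked by the quaternary C11. A transannular C1–C7 bond turns the 11-ring into a bicyclo[5.4.0]undecane whose six-membered ring (C1, C7–C11) has the substitution pattern of 2,2,6-trimethylcyclohexanone. An oxygen on C6 then makes a 1,3-diol array set up for fragmentation.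
- The unit C1(O)–C2=C3(CH3)–C4(OH) is the signature of an opened β,γ-epoxy ketone. A C1 ketone can enolise only toward C2, because C11 carries no hydrogen.

## Retrosynthetic reasoning

**22 ⇒ 21 ⇒ 17 + 20.** The last bond made is the ester C–O at C1. Both silyl ethers of 21 (phenol and C4–O) fall in one fluoride step. The acylation is placed late because the allylic ester is the most fragile group, and C4 must be blocked so that the more hindered C1–OH is the only acceptor. Acid 20 comes from vanillic acid 18 in one flask.

**17 ⇒ 16 ⇒ 15.** The C1–H bond is cut: C1 is taken back to a ketone, to be reduced under catalyst control. The C4 silyl ether goes back to the free alcohol. This leaves hydroxy enone 15, with one stereocentre and both alkenes in place.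

**15 ⇒ 13 (key disconnection).** Retrosynthetically the transannular C1–C7 bond is formed, C6 receives a sulfonate and C2=C3/C4–OH is folded back into a C3–C4 epoxide. In the forward direction one base-triggered cascade must:
- cleave C1–C7 and C6–O (Grob fragmentation), which unveils the 11-ring and fixes the Z geometry of C6=C7 from the relative configuration at C6/C7;
- open the epoxide from the new C1 enolate, which gives the E enone and releases C4–OH with the configuration stored in the epoxide.

The cut is made here because it replaces a medium-ring closure by the cleavage of a bond in a 6/7 bicycle. The bicycle is built from a cheap cyclohexanone by routine ring-forming chemistry.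

**13 ⇒ 12 ⇒ 11.** The epoxide is removed to the ring alkene C3=C4 and the mesylate to the secondary alcohol. The forward steps need chemoselective sulfonylation of C6–OH, then delivery of oxygen to the alkene face syn to the remaining C1–OH.

**11 ⇒ 10.** The C3=C4 bond of the seven-membered ring is cut (ring-closing metathesis). A cis trisubstituted alkene in a seven-membered ring is the natural outcome.

**10 ⇒ 9.** The C1–C2 bond is cut: a methallyl nucleophile is added to the C1 ketone. The addition must occur anti to the axial C7 methyl so that the ring fusion becomes cis.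

**9 ⇒ 7 ⇒ 5 ⇒ 4.** The C5–C6 bond is cut (reagent-controlled allylation of aldehyde 7). The formyl group of 7 is traced back, through the propenyl ketone 5, to the allyl group of 4. This costs two steps but lets the quaternary centre be made by a very reliable catalytic asymmetric reaction.

**4 ⇒ 3 ⇒ 1.** The C7–allyl bond is cut (decarboxylative asymmetric allylic alkylation of enol carbonate 3). Racemic 1 has a single enolisable position, so only one enolate can form. C7 becomes the source of absolute configuration, relayed C7 → C6 → C1 → epoxide → C4.

## Alternatives that were turned down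

**Alternative 1:** (textbook) Disconnection of C1–C2 in the open chain. The forward key step is a chromium-mediated Nozaki–Hiyama–Kishi macrocyclisation of the seco iodo aldehyde A1 to the C1 carbinol. Turned down for these reasons:
- an 11-membered ring with a Z trisubstituted alkene would be closed from a flexible chain against transannular strain, at high dilution;
- the new stereocentre C1 forms next to C11 without control, so 17 would come mixed with its C1 epimer A2;
- A1 needs the E vinyl iodide, the Z alkene, the C4 centre and the quaternary carbon to be built separately (well over ten linear steps) before a closure that forms a single bond.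

**Alternative 2:** Disconnection of C6=C7. The forward key step is ring-closing metathesis of the acyclic triene A3 to 17. Turned down for these reasons:
- a trisubstituted alkene would have to form in an 11-membered ring from a 1,1-disubstituted partner;
- its geometry would be set by ring strain and not by the catalyst, since Z-selective catalysts do not accept such partners;
- an E/Z mixture at the last skeletal step cannot be corrected, and oligomerisation competes.

**Alternative 3:** Four-carbon ring expansion. The forward key step is an anionic oxy-Cope rearrangement of the 1,2-dialkenylcycloheptanol A4 to the cycloundecenone A5. Turned down for these reasons: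
- the [3,3] shift necessarily places the new alkene at C5=C6 and leaves C2–C3 saturated;
- it leaves stereocentres at C3 and C7 that the target does not have;
- moving one double bond and introducing the other would cost more steps than the ring expansion saves, and A4 is no easier to make than 13.

Key step: step 10

## Route

Remarks on the chemistry:
- The ring locants of the target (C1–C11 as defined above) are used for the same atoms in every intermediate. In the bicyclic compounds they coincide with the von Baeyer numbering of bicyclo[5.4.0]undecane.
- The sense of induction of the chiral ligand and reagents is assigned from the accepted models.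
- Compound 1, compound 18 and all reagents are taken as commercially available.

Step 1
Reactants: 1 2,2,6-trimethylcyclohexan-1-one (racemic)
Product: 3 prop-2-en-1-yl 2,6,6-trimethylcyclohex-1-en-1-yl carbonate, via lithium enolate 2 (not isolated)
Conditions: LiHMDS, THF, 0 °C; allyl chloroformate, −78 °C → rt
Reagents that add atoms: allyl chloroformate, C=CCOC(=O)Cl
Why: 1 has a single α-hydrogen, so only one (tetrasubstituted) lithium enolate can form; the hard chloroformate acylates this hindered enolate on oxygen (enol carbonate formation) and so loads the allyl group for step 2.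

Step 2
Reactants: 3 prop-2-en-1-yl 2,6,6-trimethylcyclohex-1-en-1-yl carbonate
Product: 4 (2S)-2,6,6-trimethyl-2-(prop-2-en-1-yl)cyclohexan-1-one
Conditions: Pd2(dba)3 (2.5 mol %), (S)-t-BuPHOX (6 mol %), THF, 25 °C
Reagents that add atoms: none
Why: Pd-catalysed decarboxylative asymmetric allylic alkylation (enantioselective Tsuji allylation): oxidative addition and loss of CO2 give a Pd(π-allyl) enolate that recombines within the chiral P,N-ligand sphere; the (S)-ligand is expected to give the (S)-configured quaternary centre C7 (the (R)-ligand would be used if the sense proved opposite), and this centre is the source of absolute configuration for the whole route.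

Step 3
Reactants: 4 (2S)-2,6,6-trimethyl-2-(prop-2-en-1-yl)cyclohexan-1-one
Product: 5 (2S)-2,6,6-trimethyl-2-[(1E)-prop-1-en-1-yl]cyclohexan-1-one
Conditions: RuHCl(CO)(PPh3)3 (3 mol %), toluene, 80 °C
Reagents that add atoms: none
Why: Metal-hydride alkene isomerisation (insertion/β-hydride elimination) moves the terminal double bond one position to the more substituted propenyl isomer and cannot go further because C7 is quaternary; any Z isomer is of no consequence since step 4 removes the terminus.

Step 4
Reactants: 5 (2S)-2,6,6-trimethyl-2-[(1E)-prop-1-en-1-yl]cyclohexan-1-one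
Product: 7 (1S)-1,3,3-trimethyl-2-oxocyclohexane-1-carbaldehyde, via secondary ozonide 6 (not isolated)
Conditions: O3, CH2Cl2, −78 °C; then PPh3, −78 °C → rt
Reagents that add atoms: ozone, [O-][O+]=O
Why: Ozonolysis with reductive work-up excises the propenyl terminus as acetaldehyde and leaves the formyl group on the quaternary carbon; 7 cannot enolise at C7 and so cannot racemise, but it is used at once because such a β-keto aldehyde is prone to deformylation by nucleophilic base.

Step 5
Reactants: 7 (1S)-1,3,3-trimethyl-2-oxocyclohexane-1-carbaldehyde
Product: 9 (2S)-2-[(1S)-1-hydroxybut-3-en-1-yl]-2,6,6-trimethylcyclohexan-1-one, via borinate ester 8 (not isolated)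
Conditions: B-allyldiisopinocampheylborane from (+)-α-pinene (1.3 equiv), Et2O, −78 °C; then pH 7 buffer, MeOH, 30 % H2O2, 0 °C
Reagents that add atoms: B-allyldiisopinocampheylborane from (+)-α-pinene, C=CCB([C@@H]1C[C@@H]2C[C@H]([C@H]1C)C2(C)C)[C@@H]1C[C@@H]2C[C@H]([C@H]1C)C2(C)C
Why: Brown allylation through a closed chair transition state reacts only at the aldehyde (the ketone is flanked by two quaternary carbons); reagent control should place the allyl group on the Si face and give the (S)-carbinol C6, the C6–O/C7–CH3 relationship that later becomes the Z alkene; the buffered oxidative work-up avoids retro-aldol cleavage, and the minor enantiomer of 7 should be converted mainly into a separable diastereomer.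

Step 6
Reactants: 9 (2S)-2-[(1S)-1-hydroxybut-3-en-1-yl]-2,6,6-trimethylcyclohexan-1-one
Product: 10 (1R,2S)-2-[(1S)-1-hydroxybut-3-en-1-yl]-2,6,6-trimethyl-1-(2-methylprop-2-en-1-yl)cyclohexan-1-ol
Conditions: 2-methylallylmagnesium chloride (3 equiv), THF, −78 → −30 °C; sat. NH4Cl
Reagents that add atoms: 2-methylallylmagnesium chloride, CC(=C)C[Mg]Cl
Why: Allylic Grignard reagents add even to doubly neopentylic ketones (six-membered SE2′ transition state); with the magnesium-alkoxide side chain equatorial, the axial methyl groups on C7 and C11 block the equatorial trajectory, so axial attack anti to the C7 methyl should give the (1R) tertiary alcohol with the methallyl arm cis to the side chain, as needed for a cis ring fusion; low temperature suppresses retro-aldol and retro-allylation.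

Step 7
Reactants: 10 (1R,2S)-2-[(1S)-1-hydroxybut-3-en-1-yl]-2,6,6-trimethyl-1-(2-methylprop-2-en-1-yl)cyclohexan-1-ol
Product: 11 (1R,6S,7S)-3,7,11,11-tetramethylbicyclo[5.4.0]undec-3-ene-1,6-diol
Conditions: second-generation Grubbs catalyst (5 mol %), CH2Cl2 (5 mM), 40 °C
Reagents that add atoms: none
Why: Ring-closing metathesis between the 1,1-disubstituted and the monosubstituted alkene closes the seven-membered ring C1–C7 as a trisubstituted and necessarily cis cycloalkene; the two arms are cis on the cyclohexane, free hydroxyls are tolerated and loss of ethylene drives the reaction.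

Step 8
Reactants: 11 (1R,6S,7S)-3,7,11,11-tetramethylbicyclo[5.4.0]undec-3-ene-1,6-diol
Product: 12 (1R,6S,7S)-1-hydroxy-3,7,11,11-tetramethylbicyclo[5.4.0]undec-3-en-6-yl methanesulfonate
Conditions: MsCl (1.2 equiv), Et3N, CH2Cl2, −20 → 0 °C
Reagents that add atoms: methanesulfonyl chloride, CS(=O)(=O)Cl
Why: Sulfonylation through the sulfene occurs at the secondary C6–OH, the tertiary C1–OH between two quaternary carbons being far slower; without an alkoxide at C1 the mesylate does not fragment.

Step 9
Reactants: 12 (1R,6S,7S)-1-hydroxy-3,7,11,11-tetramethylbicyclo[5.4.0]undec-3-en-6-yl methanesulfonate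
Product: 13 (1R,3R,4S,6S,7S)-3,4-epoxy-1-hydroxy-3,7,11,11-tetramethylbicyclo[5.4.0]undecan-6-yl methanesulfonate
Conditions: VO(acac)2 (5 mol %), t-BuOOH (1.5 equiv), CH2Cl2, 0 °C → rt
Reagents that add atoms: tert-butyl hydroperoxide, CC(C)(C)OO
Why: Vanadium-catalysed hydroxyl-directed epoxidation of a homoallylic alcohol: the vanadate ester of the only free hydroxyl (C1–OH) delivers oxygen to the C3=C4 face syn to C1–O, which sets C4 as S (and C3 as R); the mesylate is inert to these conditions.

Step 10
Reactants: 13 (1R,3R,4S,6S,7S)-3,4-epoxy-1-hydroxy-3,7,11,11-tetramethylbicyclo[5.4.0]undecan-6-yl methanesulfonate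
Product: 15 (2E,4S,6Z)-4-hydroxy-3,7,11,11-tetramethylcycloundeca-2,6-dien-1-one, via epoxy ketone 14 (not isolated)
Conditions: KOt-Bu (1.3 equiv), t-BuOH/THF (1:1), 0 °C → rt; then sat. NH4Cl
Reagents that add atoms: none
Why: Deprotonation of the tertiary C1–OH triggers a Grob (Wharton-type) fragmentation in which the oxygen lone pair pushes, the C1–C7 σ-bond shared by both rings breaks and mesylate leaves from C6 in one concerted anti-periplanar event, the closest precedent being the base-induced fragmentation of bicyclic 1,3-diol monosulfonates to medium-ring cycloalkenones. No ring is closed by bond formation: the 11-membered ring C1–C11 is unveiled from the fused 6/7 system by cleaving the bridging bond, so the entropic and transannular penalties of a medium-ring closure do not arise. The geometry of the new C6=C7 bond is stereospecific: in the cis-fused conformer with the C6–OMs bond equatorial and anti to C1–C7, the (6S,7S) configuration holds C5 anti to the C7 methyl and gauche to C8, which can only give the Z alkene. The released C1 ketone 14 can enolise only toward C2 because C11 is quaternary, and the enolate opens the β,γ-epoxide by E1cB cleavage of the C3–O bond (the standard base isomerisation of β,γ-epoxy ketones to γ-hydroxy enones), giving the conjugated C2=C3 alkene and the C4 alkoxide. No new stereocentre is created: C4 keeps the S configuration installed in step 9 because its C–O bond is never broken, while C1, C6 and C7 are consumed and their information is turned into alkene geometry. The step needs fragmentation to win over oxetane formation or E2 elimination, which the neopentylic C6 and the fixed anti-periplanar alignment should secure, and E over Z at C2=C3, for which the reversible epoxide opening under alkoxide conditions should let the E enone of the natural ring system accumulate. Only a small excess of base in tert-butanol at or below room temperature is used so that the product alkoxide, a 3-oxido-1,5-diene, stays hydrogen-bonded and does not undergo anionic oxy-Cope ring contraction.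

Step 11
Reactants: 15 (2E,4S,6Z)-4-hydroxy-3,7,11,11-tetramethylcycloundeca-2,6-dien-1-one
Product: 16 (2E,4S,6Z)-4-[(tert-butyldimethylsilyl)oxy]-3,7,11,11-tetramethylcycloundeca-2,6-dien-1-one
Conditions: TBSCl, imidazole, DMF, rt
Reagents that add atoms: tert-butyldimethylsilyl chloride, CC(C)(C)[Si](C)(C)Cl
Why: Standard silylation of the unhindered secondary allylic alcohol; blocking C4–OH now leaves C1 as the only oxygen to be acylated later, and imidazole is too weak a base to deprotonate the enone at the γ-position.

Step 12
Reactants: 16 (2E,4S,6Z)-4-[(tert-butyldimethylsilyl)oxy]-3,7,11,11-tetramethylcycloundeca-2,6-dien-1-one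
Product: 17 (1R,2E,4S,6Z)-4-[(tert-butyldimethylsilyl)oxy]-3,7,11,11-tetramethylcycloundeca-2,6-dien-1-ol
Conditions: (S)-Me-CBS (0.5 equiv), catecholborane (2 equiv), toluene, −78 → −30 °C; then MeOH, 1 M NaOH wash
Reagents that add atoms: none
Why: Corey–Bakshi–Shibata reduction gives 1,2-reduction of the enone under catalyst control; with the quaternary C11 flank acting as the large substituent, the (S)-oxazaborolidine should deliver hydride to give the (1R) allylic alcohol, and catecholborane does not hydroborate the trisubstituted alkene at this temperature.

Step 13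
Reactants: 18 4-hydroxy-3-methoxybenzoic acid (vanillic acid)
Product: 20 4-[(tert-butyldimethylsilyl)oxy]-3-methoxybenzoic acid, via bis-silyl derivative 19 (not isolated)
Conditions: TBSCl (2.5 equiv), imidazole, DMF, rt; then AcOH/THF/H2O, rt
Reagents that add atoms: tert-butyldimethylsilyl chloride, CC(C)(C)[Si](C)(C)Cl
Why: Exhaustive silylation of phenol and acid followed by selective hydrolysis of the labile silyl ester (the aryl silyl ether survives dilute aqueous acetic acid) gives the phenol-protected acid in one flask.

Step 14
Reactants: 17 (1R,2E,4S,6Z)-4-[(tert-butyldimethylsilyl)oxy]-3,7,11,11-tetramethylcycloundeca-2,6-dien-1-ol; 20 4-[(tert-butyldimethylsilyl)oxy]-3-methoxybenzoic acid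
Product: 21 (1R,2E,4S,6Z)-4-[(tert-butyldimethylsilyl)oxy]-3,7,11,11-tetramethylcycloundeca-2,6-dien-1-yl 4-[(tert-butyldimethylsilyl)oxy]-3-methoxybenzoate
Conditions: EDC·HCl, DMAP (1.5 equiv), CH2Cl2, rt → 40 °C
Reagents that add atoms: none
Why: Steglich esterification: the acylpyridinium formed from 20 and DMAP acylates the hindered neopentylic allylic C1–OH with retention at C1; C4 is blocked as its silyl ether, so only C1 can be acylated.

Step 15
Reactants: 21 (1R,2E,4S,6Z)-4-[(tert-butyldimethylsilyl)oxy]-3,7,11,11-tetramethylcycloundeca-2,6-dien-1-yl 4-[(tert-butyldimethylsilyl)oxy]-3-methoxybenzoate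
Product: 22 (1R,2E,4S,6Z)-4-hydroxy-3,7,11,11-tetramethylcycloundeca-2,6-dien-1-yl 4-hydroxy-3-methoxybenzoate
Conditions: TBAF (3 equiv), AcOH (3 equiv), THF, 0 °C → rt
Reagents that add atoms: none
Why: Fluoride cleaves the aryl and the secondary allylic silyl ether in one operation; acetic acid buffers the phenoxide and alkoxide so that the allylic benzoate is not hydrolysed, and the E geometry keeps O1 and O4 too far apart for acyl migration.

## Compound list

1 | 2,2,6-trimethylcyclohexan-1-one (racemic) | CC1CCCC(C)(C)C1=O | starting material
2 | lithium 2,6,6-trimethylcyclohex-1-en-1-olate | [Li+].[O-]C1=C(C)CCCC1(C)C | intermediate (not isolated)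
3 | prop-2-en-1-yl 2,6,6-trimethylcyclohex-1-en-1-yl carbonate | C=CCOC(=O)OC1=C(C)CCCC1(C)C | intermediate
4 | (2S)-2,6,6-trimethyl-2-(prop-2-en-1-yl)cyclohexan-1-one | C=CC[C@]1(C)CCCC(C)(C)C1=O | intermediate
5 | (2S)-2,6,6-trimethyl-2-[(1E)-prop-1-en-1-yl]cyclohexan-1-one | C/C=C/[C@]1(C)CCCC(C)(C)C1=O | intermediate
6 | (2S)-2,6,6-trimethyl-2-(5-methyl-1,2,4-trioxolan-3-yl)cyclohexan-1-one (secondary ozonide) | CC1OOC(O1)[C@]2(C)CCCC(C)(C)C2=O | intermediate (not isolated)
7 | (1S)-1,3,3-trimethyl-2-oxocyclohexane-1-carbaldehyde | O=C[C@]1(C)CCCC(C)(C)C1=O | intermediate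
8 | (1S)-1-[(1S)-1,3,3-trimethyl-2-oxocyclohexyl]but-3-en-1-yl diisopinocampheylborinate | C=CC[C@H](OB([C@@H]2C[C@@H]3C[C@H]([C@H]2C)C3(C)C)[C@@H]2C[C@@H]3C[C@H]([C@H]2C)C3(C)C)[C@]1(C)CCCC(C)(C)C1=O | intermediate (not isolated)
9 | (2S)-2-[(1S)-1-hydroxybut-3-en-1-yl]-2,6,6-trimethylcyclohexan-1-one | C=CC[C@H](O)[C@]1(C)CCCC(C)(C)C1=O | intermediate
10 | (1R,2S)-2-[(1S)-1-hydroxybut-3-en-1-yl]-2,6,6-trimethyl-1-(2-methylprop-2-en-1-yl)cyclohexan-1-ol | C=CC[C@H](O)[C@]1(C)CCCC(C)(C)[C@]1(O)CC(C)=C | intermediate
11 | (1R,6S,7S)-3,7,11,11-tetramethylbicyclo[5.4.0]undec-3-ene-1,6-diol | C[C@@]12CCCC(C)(C)[C@]1(O)CC(C)=CC[C@@H]2O | intermediate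
12 | (1R,6S,7S)-1-hydroxy-3,7,11,11-tetramethylbicyclo[5.4.0]undec-3-en-6-yl methanesulfonate | C[C@@]12CCCC(C)(C)[C@]1(O)CC(C)=CC[C@@H]2OS(C)(=O)=O | intermediate
13 | (1R,3R,4S,6S,7S)-3,4-epoxy-1-hydroxy-3,7,11,11-tetramethylbicyclo[5.4.0]undecan-6-yl methanesulfonate | C[C@@]12CCCC(C)(C)[C@]1(O)C[C@@]3(C)O[C@H]3C[C@@H]2OS(C)(=O)=O | intermediate
14 | (3R,4S,6Z)-3,4-epoxy-3,7,11,11-tetramethylcycloundec-6-en-1-one | O=C1C[C@@]2(C)O[C@H]2C/C=C(/C)CCCC1(C)C | intermediate (not isolated)
15 | (2E,4S,6Z)-4-hydroxy-3,7,11,11-tetramethylcycloundeca-2,6-dien-1-one | O=C1/C=C(\C)[C@@H](O)C/C=C(/C)CCCC1(C)C | intermediate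
16 | (2E,4S,6Z)-4-[(tert-butyldimethylsilyl)oxy]-3,7,11,11-tetramethylcycloundeca-2,6-dien-1-one | O=C1/C=C(\C)[C@@H](O[Si](C)(C)C(C)(C)C)C/C=C(/C)CCCC1(C)C | intermediate
17 | (1R,2E,4S,6Z)-4-[(tert-butyldimethylsilyl)oxy]-3,7,11,11-tetramethylcycloundeca-2,6-dien-1-ol | O[C@@H]1/C=C(\C)[C@@H](O[Si](C)(C)C(C)(C)C)C/C=C(/C)CCCC1(C)C | intermediate
18 | 4-hydroxy-3-methoxybenzoic acid (vanillic acid) | COc1cc(C(=O)O)ccc1O | starting material
19 | tert-butyldimethylsilyl 4-[(tert-butyldimethylsilyl)oxy]-3-methoxybenzoate | COc1cc(C(=O)O[Si](C)(C)C(C)(C)C)ccc1O[Si](C)(C)C(C)(C)C | intermediate (not isolated)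
20 | 4-[(tert-butyldimethylsilyl)oxy]-3-methoxybenzoic acid | COc1cc(C(=O)O)ccc1O[Si](C)(C)C(C)(C)C | intermediate
21 | (1R,2E,4S,6Z)-4-[(tert-butyldimethylsilyl)oxy]-3,7,11,11-tetramethylcycloundeca-2,6-dien-1-yl 4-[(tert-butyldimethylsilyl)oxy]-3-methoxybenzoate | COc1cc(C(=O)O[C@@H]2/C=C(\C)[C@@H](O[Si](C)(C)C(C)(C)C)C/C=C(/C)CCCC2(C)C)ccc1O[Si](C)(C)C(C)(C)C | intermediate
22 | (1R,2E,4S,6Z)-4-hydroxy-3,7,11,11-tetramethylcycloundeca-2,6-dien-1-yl 4-hydroxy-3-methoxybenzoate | COc1cc(C(=O)O[C@@H]2/C=C(\C)[C@@H](O)C/C=C(/C)CCCC2(C)C)ccc1O | target

## Step count and least certain steps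

Total step count: 15. Longest linear sequence: 14 steps (1 → 22 through steps 1–12, 14 and 15). Step 13 is a one-step side branch from 18.

**Step 10 (key step).** Three processes could divert the cascade once the ring has opened, all of them reactions of the free C4 alkoxide or of excess base:
- anionic oxy-Cope ring contraction of the 3-oxido-1,5-diene;
- base-mediated redox isomerisation of the γ-hydroxy enone to a saturated 1,4-diketone, with loss of the C4 centre;
- formation of the C2=C3 bond with the wrong geometry.

Less likely, the C1 alkoxide could close an oxetane onto C6 if the anti-periplanar conformer is poorly populated.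

Fallback: separate the two events and change the mechanism of the second. From 13, exactly one equivalent of KHMDS in THF at −78 °C, quenched cold with acetic acid, should stop at the epoxy ketone 14, because the base is consumed by the fragmentation. Soft enolisation of 14 with TBSOTf and Et3N in CH2Cl2 then opens the silyl-activated epoxide from the enol side. The C4 oxygen emerges directly as its silyl ether and is never an alkoxide. This joins the route at 16 and also saves step 11.

**Step 6.** The methallyl nucleophile could add with poor facial selectivity to the C1 ketone, or the magnesium aldolate could undergo retro-aldol cleavage. The wrong C1 epimer would lead to a trans-fused bicycle that cannot give the Z alkene.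

Fallback: a temporary silicon tether. From 9, silylation of C6–OH with chloro(dimethyl)(2-methylallyl)silane and imidazole gives the (S,S)-configured allylsilyl ether F1. Lewis acid activation of the ketone (TiCl4, CH2Cl2, −78 °C) should then transfer the methallyl group intramolecularly from the side of the C7–C6 bond. Aqueous work-up cleaves the residual O–Si bond and returns the route at 10.

**Step 9.** The hindered tertiary C1–OH may bind vanadium poorly. Oxygen delivery could then lose its direction and the epoxide would form with poor facial selectivity, which would erode the configuration at C4.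

Fallback: reverse the facial bias of non-directed oxidation by a two-step halohydrin sequence. From 12, NBS in aqueous THF should form the bromonium ion on the sterically open face and water should open it at the tertiary C3, giving the bromohydrin F2. Brief treatment with K2CO3 in MeOH at 0 °C closes the epoxide on the face opposite to direct peracid attack and returns the route at 13. If the open face is the one syn to C1–OH, a peracid gives 13 directly.

**Step 12.** The oxazaborolidine may not distinguish the quaternary C11 flank from the alkenyl flank, or the doubly hindered ketone may react sluggishly. The result would be low selectivity at C1.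

Fallback: reduce 16 under substrate control (NaBH4, CeCl3, MeOH, −78 °C; Luche reduction). If the (1S)-epimer F3 predominates, esterify it with acid 20 under Mitsunobu conditions (PPh3, DIAD, toluene). This forms the C1–O bond with inversion and joins the route at 21. Both epimers can thus be channelled to the same ester.

**Step 5.** Reagent control by the allylborane may be eroded by the intrinsic facial bias of the α-quaternary aldehyde (mismatched double stereodifferentiation). This would give mixtures at C6 and, later, E/Z mixtures at C6=C7.

Fallback: set C6 by ketone reduction instead of C–C bond formation. From 7, an unselective indium-mediated Barbier allylation (allyl bromide, In, THF/H2O) gives 9 together with its C6 epimer F4. Dess–Martin oxidation of the mixture gives the single diketone F5. (R)-Me-CBS/BH3 reduction of the side-chain ketone, where the quaternary C7 is the large substituent and the allylic CH2 the small one, should return the (S)-carbinol 9. The ring ketone is too hindered to compete.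

## Further compounds

F0 | step 10 | none | none
F1 | step 6 | (2S)-2-[(1S)-1-{[dimethyl(2-methylprop-2-en-1-yl)silyl]oxy}but-3-en-1-yl]-2,6,6-trimethylcyclohexan-1-one | C=CC[C@H](O[Si](C)(C)CC(C)=C)[C@]1(C)CCCC(C)(C)C1=O
F2 | step 9 | (1R,3R,4R,6S,7S)-4-bromo-1,3-dihydroxy-3,7,11,11-tetramethylbicyclo[5.4.0]undecan-6-yl methanesulfonate | C[C@@]12CCCC(C)(C)[C@]1(O)C[C@@](C)(O)[C@H](Br)C[C@@H]2OS(C)(=O)=O
F3 | step 12 | (1S,2E,4S,6Z)-4-[(tert-butyldimethylsilyl)oxy]-3,7,11,11-tetramethylcycloundeca-2,6-dien-1-ol | O[C@H]1/C=C(\C)[C@@H](O[Si](C)(C)C(C)(C)C)C/C=C(/C)CCCC1(C)C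
F4 | step 5 | (2S)-2-[(1R)-1-hydroxybut-3-en-1-yl]-2,6,6-trimethylcyclohexan-1-one | C=CC[C@@H](O)[C@]1(C)CCCC(C)(C)C1=O
F5 | step 5 | (2S)-2-(but-3-enoyl)-2,6,6-trimethylcyclohexan-1-one | C=CCC(=O)[C@]1(C)CCCC(C)(C)C1=O
A1 | alternative 1 | (5Z,8S,9E)-8-[(tert-butyldimethylsilyl)oxy]-10-iodo-2,2,6,9-tetramethyldeca-5,9-dienal | O=CC(C)(C)CCC/C(C)=C\C[C@H](O[Si](C)(C)C(C)(C)C)/C(C)=C/I
A2 | alternative 1 | (1S,2E,4S,6Z)-4-[(tert-butyldimethylsilyl)oxy]-3,7,11,11-tetramethylcycloundeca-2,6-dien-1-ol | O[C@H]1/C=C(\C)[C@@H](O[Si](C)(C)C(C)(C)C)C/C=C(/C)CCCC1(C)C
A3 | alternative 2 | (3R,4E,6S)-6-[(tert-butyldimethylsilyl)oxy]-2,2,5,9-tetramethyl... open-chain triene: (4S,6E,8R)-4-[(tert-butyldimethylsilyl)oxy]-5,9,9,13-tetramethyltetradeca-1,5,13-trien-8-ol | C=CC[C@H](O[Si](C)(C)C(C)(C)C)/C(C)=C/[C@@H](O)C(C)(C)CCCC(C)=C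
A4 | alternative 3 | 2-[(E)-2-methoxyethenyl]-3,7,7-trimethyl-1-[(E)-prop-1-en-1-yl]cycloheptan-1-ol | C/C=C/C1(O)C(C)(C)CCCC(C)C1/C=C/OC
A5 | alternative 3 | 4-methoxy-3,7,11,11-tetramethylcycloundec-5-en-1-one | COC1C=CC(C)CCCC(C)(C)C(=O)CC1C
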